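The earlier runs and the new flask are simulated for an exercise; the scatter is artificial.

The easy step was to divide one peak by another, other capture product Q over target P, in a series where substrate concentration changed and the equivalents stayed put.

the same everywhere: protic impurity 1.18 mM

| charge | substrate | first nucleophile | second nucleophile | remark | time |
|---|---|---|---|---|---|
| green | 0.029 M | 2 equiv | 1 equiv | run made earlier |  |
| amber | 0.044 M | 2 equiv | 1 equiv | run made earlier |  |
| flask | 0.059 M | 2.00 equiv | 1.00 equiv |  | 80 min |

| run | time / min | other capture product / % | target / % | substrate / % |
|---|---|---|---|---|
| green | 8.00 | 12.3 | 6.1 | 17.6 |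
| green | 20.0 | 16.6 | 7.0 | 0 |
| green | 40.0 | 17.0 | 7.6 | 0 |
| green | 60.0 | 16.8 | 6.2 | 0.3 |
| green | 80.0 | 18.0 | 7.4 | 0 |
| amber | 6.00 | 17.2 | 7.5 | 26.8 |
| amber | 12.0 | 21.0 | 7.9 | 9.6 |
| amber | 25.0 | 21.7 | 10.3 | 0.5 |
| amber | 40.0 | 22.1 | 8.6 | 0 |
| amber | 80.0 | 24.4 | 9.4 | 1.4 |

(each reading ± 1 percentage point)

- the analysis behind the earlier runs scatters by 1 percentage point, standard deviation
- reactions considered so far: substrate -> intermediate; first nucleophile + intermediate -> target; second nucleophile + intermediate -> other capture product; intermediate -> solvolysis product; first nucleophile -> decomposed reagent; second nucleophile + protic impurity -> quenched reagent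

- share of other capture product in other capture product plus target at 6.0 s
- share of other capture product in other capture product plus target at 80 min
- which of other capture product and target there is more of at 80 min

1. On the plateaus I pooled the late readings into the end ratio ρ, Q over P once substrate has reacted, and got 2.42, a share ρ/(1+ρ) of 70.8 %. Green alone read 70.8 % and amber alone 70.7 %, so I carried that share to the flask.

2. Q and P both form from the intermediate, so I took their momentary ratio as σD/B, with σ the selectivity factor and D and B the second and first nucleophile concentrations. I therefore expected ρ, with substrate and B lost at a fixed pace, to follow the charged D/B.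

3. In one extreme, B and D both stay near their charge while substrate reacts, the ratio holds steady, and the start share equals the end share. In the other, B decays at once, P forms first, and the start share falls far below the end share. Between them, with substrate loss k and B loss kd, P approaches its plateau at x = k + kd, and the start ratio is s = ρk/x.

4. Amber's substrate reading gave k = 0.219 min⁻¹, and its first target reading against the plateau gave x = 0.264 min⁻¹, faster. So I put the flask's start share near 66.8 %, a soft figure resting on a single substrate reading and a single target reading.

The forecast said 65 % (60 % to 70 %) at the start, slightly below mine, and 71 % (68.5 % to 73.5 %) at the end, with other capture product ahead: “Target is front-loaded”.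

The flask gave 51.0 % at 6.0 s and 72.4 % at 80 min, with other capture product ahead, 27.3 % against 10.4 %.

substrate → intermediate (k = 0.00370 s⁻¹); first nucleophile + intermediate → target (k = 1.90 M⁻¹ s⁻¹); second nucleophile + intermediate → other capture product (k = 3.90 M⁻¹ s⁻¹); intermediate → solvolysis product (k = 0.440 s⁻¹); first nucleophile → decomposed reagent (k = 0.00610 s⁻¹); second nucleophile + protic impurity → quenched reagent (k = 1.70 M⁻¹ s⁻¹) The flask's end share stood near ρ's share, but its start share lay 14 percentage points below the forecast, and the flask's ratio of Q to P grew 2.52-fold between those times, with half-lives of 1.9 min for first nucleophile by its decomposition alone and 3.1 min for substrate by its step to intermediate alone. For the neighbouring flask, the same but with 0.800 equiv of first nucleophile, scaling ρ by the charges gives 6.04, a share of 85.8 %, and that flask gave 86.2 %.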